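**Assumption:** 1,2-bis(trimethylsilyloxy)cyclobutene is counted as a six-heavy-atom C4O2 unit carrying two silyl protecting groups; step 3 is written for the ligand enantiomer that delivers (4S,5S)-10.

**Retrosynthetic overview**
1. Target 13 ⇐ Pinnick oxidation and linear hydroformylation of the terminal alkene of tertiary acetate 11, itself from alcohol 10.
2. Alcohol 10 ⇐ enantiotopic-carbonyl-selective 1,2-addition of a hept-6-enyl zinc reagent to the Cs-symmetric ene-dione 6; this one event sets both stereocentres.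
3. Ene-dione 6 ⇐ dehydrogenation of 2-pentenylcyclopentane-1,3-dione 4.
4. The only ring is made by a four-to-five ring expansion: Mukaiyama aldol of 1,2-bis(trimethylsilyloxy)cyclobutene with (Z)-hex-3-enal, then a pinacol-type 1,2-acyl shift.
5. Starting materials: (Z)-hex-3-enal, 1,2-bis(trimethylsilyloxy)cyclobutene, 7-bromohept-1-ene.

**Route**

Step 1
Reactants: 1 (Z)-hex-3-enal; 2 1,2-bis(trimethylsilyloxy)cyclobutene
Product: 4 2-[(2Z)-pent-2-en-1-yl]cyclopentane-1,3-dione, via silylated cyclobutanone aldol adduct 3 (not isolated)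
Conditions: TMSOTf (5 mol %), CH2Cl2, −78 °C; then CF3CO2H/CH2Cl2 (1:4), 0 → 23 °C
Reagents that add atoms: none
Why: Mukaiyama aldol of the electron-rich bis-silyl enediol gives the 2-silyloxy-2-(1-silyloxyalkyl)cyclobutanone, and acid then triggers a pinacol-type 1,2-acyl shift (geminal acylation) in which the ring acyl carbon migrates to the ionising carbinol carbon, driven by strain release and formation of the silyloxy-stabilised cation, to give the achiral 2-substituted cyclopentane-1,3-dione (no stereocentre to set).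

Step 2
Reactants: 4 2-[(2Z)-pent-2-en-1-yl]cyclopentane-1,3-dione
Product: 6 2-[(2Z)-pent-2-en-1-yl]cyclopent-4-ene-1,3-dione, via 4-phenylselanyl dione 5 (not isolated)
Conditions: LDA (2.2 equiv), THF/DMPU, −78 → 0 °C; PhSeBr (1.05 equiv), −78 °C; AcOH; then NaIO4, THF/H2O, 0 → 23 °C
Reagents that add atoms: none
Why: The dianion of the enolised dione reacts with the selenium electrophile at the more basic C4 terminus, and selenoxide syn-elimination can only go toward C5, giving the ring alkene; the product stays diketonic because its enol would be a hydroxycyclopentadienone (no stereocentre).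

Step 3
Reactants: 6 2-[(2Z)-pent-2-en-1-yl]cyclopent-4-ene-1,3-dione; 7 7-bromohept-1-ene
Product: 10 (4S,5S)-4-(hept-6-en-1-yl)-4-hydroxy-5-[(2Z)-pent-2-en-1-yl]cyclopent-2-en-1-one, via hept-6-en-1-ylmagnesium bromide 8 (not isolated), via bis(hept-6-en-1-yl)zinc 9 (not isolated)
Conditions: 7, Mg, Et2O; ZnCl2 (0.5 equiv), then 1,4-dioxane, filter; then 6, Ti(OiPr)4 (1.2 equiv), trans-1,2-bis(hydroxycamphorsulfonamido)cyclohexane (10 mol %, enantiomer that gives 10), toluene, −20 °C; aqueous work-up
Reagents that add atoms: none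
Why: Proposed new method: a titanium bis(sulfonamide)-diol complex activates one carbonyl of the Cs-symmetric ene-dione and transfers a primary alkyl group from the weakly basic dialkylzinc in a 1,2-sense to the Re face; the substrate only accepts attack anti to the pentenyl group, so only the carbonyl whose Re face is anti reacts, which fixes C4 (S, chain trans to pentenyl) and thereby makes the former C2 the (S)-configured C5, while mismatched attack would give a separable diastereomer and not the enantiomer; the closest known reaction type is the titanium/bis(sulfonamide)-catalysed enantioselective addition of dialkylzincs to ketones and cyclic enones, which has not been shown for desymmetrising a 2-monosubstituted cyclopent-4-ene-1,3-dione.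

Step 4
Reactants: 10 (4S,5S)-4-(hept-6-en-1-yl)-4-hydroxy-5-[(2Z)-pent-2-en-1-yl]cyclopent-2-en-1-one
Product: 11 (1S,5S)-1-(hept-6-en-1-yl)-4-oxo-5-[(2Z)-pent-2-en-1-yl]cyclopent-2-en-1-yl acetate
Conditions: Ac2O (3 equiv), Sc(OTf)3 (2 mol %), MeCN, −20 °C
Reagents that add atoms: acetic anhydride, CC(=O)OC(C)=O
Why: Lewis-acid-catalysed acylation esterifies hindered tertiary alcohols without base, so the β-oxy ketone is not exposed to enolisation, elimination or C5 epimerisation, and O-acylation leaves both stereocentres untouched.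

Step 5
Reactants: 11 (1S,5S)-1-(hept-6-en-1-yl)-4-oxo-5-[(2Z)-pent-2-en-1-yl]cyclopent-2-en-1-yl acetate
Product: 12 (1S,5S)-4-oxo-1-(8-oxooctyl)-5-[(2Z)-pent-2-en-1-yl]cyclopent-2-en-1-yl acetate
Conditions: CO/H2 (1:1, 10 bar), Rh(acac)(CO)2 (1 mol %), BiPhePhos (2 mol %), toluene, 60 °C
Reagents that add atoms: carbon monoxide, [C-]#[O+]
Why: Linear-selective rhodium-catalysed hydroformylation converts the monosubstituted alkene far faster than the Z-1,2-disubstituted alkene or the conjugated enone and adds the missing eighth chain carbon under neutral conditions (no stereocentre affected).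

Step 6
Reactants: 12 (1S,5S)-4-oxo-1-(8-oxooctyl)-5-[(2Z)-pent-2-en-1-yl]cyclopent-2-en-1-yl acetate
Product: 13 8-[(1S,5S)-1-(acetyloxy)-4-oxo-5-[(2Z)-pent-2-en-1-yl]cyclopent-2-en-1-yl]octanoic acid
Conditions: NaClO2, NaH2PO4, 2-methylbut-2-ene, t-BuOH/H2O, 0 → 23 °C
Reagents that add atoms: sodium chlorite, [Na+].[O-]Cl=O
Why: Pinnick oxidation converts only the aldehyde to the acid at mildly acidic pH, with 2-methylbut-2-ene scavenging HOCl so that the Z-alkene, the enone, the tertiary acetate and the epimerisable C5 survive.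

**Compound list**
1 | (Z)-hex-3-enal | CC/C=C\CC=O | starting material
2 | 1,2-bis(trimethylsilyloxy)cyclobutene | C[Si](C)(C)OC1=C(O[Si](C)(C)C)CC1 | starting material
3 | 2-[(3Z)-1-(trimethylsilyloxy)hex-3-en-1-yl]-2-(trimethylsilyloxy)cyclobutan-1-one (diastereomer mixture) | CC/C=C\CC(O[Si](C)(C)C)C1(O[Si](C)(C)C)CCC1=O | intermediate
4 | 2-[(2Z)-pent-2-en-1-yl]cyclopentane-1,3-dione (mainly as its enol) | CC/C=C\CC1C(=O)CCC1=O | intermediate
5 | 4-(phenylselanyl)-2-[(2Z)-pent-2-en-1-yl]cyclopentane-1,3-dione | CC/C=C\CC1C(=O)CC([Se]c2ccccc2)C1=O | intermediate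
6 | 2-[(2Z)-pent-2-en-1-yl]cyclopent-4-ene-1,3-dione | CC/C=C\CC1C(=O)C=CC1=O | intermediate
7 | 7-bromohept-1-ene | BrCCCCCC=C | starting material
8 | hept-6-en-1-ylmagnesium bromide | C=CCCCCC[Mg]Br | intermediate
9 | bis(hept-6-en-1-yl)zinc | C=CCCCCC[Zn]CCCCCC=C | intermediate
10 | (4S,5S)-4-(hept-6-en-1-yl)-4-hydroxy-5-[(2Z)-pent-2-en-1-yl]cyclopent-2-en-1-one (OH cis to pentenyl) | CC/C=C\C[C@@H]1C(=O)C=C[C@]1(CCCCCC=C)O | intermediate
11 | (1S,5S)-1-(hept-6-en-1-yl)-4-oxo-5-[(2Z)-pent-2-en-1-yl]cyclopent-2-en-1-yl acetate | CC/C=C\C[C@@H]1C(=O)C=C[C@]1(CCCCCC=C)OC(C)=O | intermediate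
12 | (1S,5S)-4-oxo-1-(8-oxooctyl)-5-[(2Z)-pent-2-en-1-yl]cyclopent-2-en-1-yl acetate | CC/C=C\C[C@@H]1C(=O)C=C[C@]1(CCCCCCCC=O)OC(C)=O | intermediate
13 | 8-[(1S,5S)-1-(acetyloxy)-4-oxo-5-[(2Z)-pent-2-en-1-yl]cyclopent-2-en-1-yl]octanoic acid (acetoxy cis to pentenyl, C8 chain trans) | CC/C=C\C[C@@H]1C(=O)C=C[C@]1(CCCCCCCC(=O)O)OC(C)=O | target

**Step count and risks**
Total step count: 6. Longest linear sequence: 6 steps (1 → 4 → 6 → 10 → 11 → 12 → 13); the zinc reagent is made and used in the flask of step 3.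

Three steps most likely to fail:

- **Step 3 (the proposed new step).** The C–H between the two carbonyls of 6 is a strong carbon acid, so zinc or titanium enolate formation may outrun alkyl transfer. Conjugate addition to the ene-dione and retro-aldol scrambling of the product alkoxide are further risks. The fallback uses known chemistry, sets out from 6 and returns at 10. Corey–Bakshi–Shibata reduction with (S)-Me-CBS and catecholborane in toluene at −78 °C reduces one enantiotopic carbonyl with hydride anti to the side chain. This gives (4R,5R)-4-hydroxy-5-[(2Z)-pent-2-en-1-yl]cyclopent-2-en-1-one F3, in which the remaining α-proton is that of an ordinary ketone. Addition of 8 (2.5 equiv, made from 7) with anhydrous CeCl3 in THF at −78 °C, anti to the pentenyl group, gives (1S,4R,5R)-1-(hept-6-en-1-yl)-5-[(2Z)-pent-2-en-1-yl]cyclopent-2-ene-1,4-diol F4. MnO2 in CH2Cl2 oxidises only the secondary allylic alcohol and delivers 10.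

- **Step 2.** The dianion may be poorly soluble or react at C2, and 6 is a sensitive Michael acceptor. The fallback sets out from 4 and returns at 6. Double O-silylation with TMSOTf/Et3N in CH2Cl2 gives 1,3-bis(trimethylsilyloxy)-2-[(2Z)-pent-2-en-1-yl]cyclopenta-1,3-diene F1. Saegusa–Ito oxidation with Pd(OAc)2 in MeCN gives 3-(trimethylsilyloxy)-2-[(2Z)-pent-2-en-1-yl]cyclopenta-2,4-dien-1-one F2, which is hydrolysed on aqueous work-up to 6.

- **Step 5.** Rhodium hydride may isomerise the skipped Z-alkene, hydrogenate the enone or give branched aldehyde. The fallback sets out from 10 and returns at 13. Palladium-catalysed linear hydrocarboxylation of the terminal alkene with formic acid (Pd(OAc)2, triarylphosphine, catalytic Ac2O, toluene, 80 °C) gives 8-[(1S,5S)-1-hydroxy-4-oxo-5-[(2Z)-pent-2-en-1-yl]cyclopent-2-en-1-yl]octanoic acid F5. Ac2O/Sc(OTf)3 acetylation, followed by aqueous hydrolysis of the mixed anhydride, gives 13.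

**Further compounds**
F1 | step 2 | 1,3-bis(trimethylsilyloxy)-2-[(2Z)-pent-2-en-1-yl]cyclopenta-1,3-diene | CC/C=C\CC1=C(O[Si](C)(C)C)CC=C1O[Si](C)(C)C
F2 | step 2 | 3-(trimethylsilyloxy)-2-[(2Z)-pent-2-en-1-yl]cyclopenta-2,4-dien-1-one | CC/C=C\CC1=C(O[Si](C)(C)C)C=CC1=O
F3 | step 3 | (4R,5R)-4-hydroxy-5-[(2Z)-pent-2-en-1-yl]cyclopent-2-en-1-one | CC/C=C\C[C@@H]1[C@H](O)C=CC1=O
F4 | step 3 | (1S,4R,5R)-1-(hept-6-en-1-yl)-5-[(2Z)-pent-2-en-1-yl]cyclopent-2-ene-1,4-diol | CC/C=C\C[C@@H]1[C@H](O)C=C[C@]1(CCCCCC=C)O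
F5 | step 5 | 8-[(1S,5S)-1-hydroxy-4-oxo-5-[(2Z)-pent-2-en-1-yl]cyclopent-2-en-1-yl]octanoic acid | CC/C=C\C[C@@H]1C(=O)C=C[C@]1(CCCCCCCC(=O)O)O
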